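Sterhirsutin D is cut at its dihydropyran into (+)-β-caryophyllene, whose E-C4′=C5′ bond is the dienophile, and a 4-methylene-5,6-dione of the triquinane acid, the oxadiene. The caryophyllane half is a cyclobutane and a nine-membered ring that share the C1′–C9′ bond; their common periphery is an eleven-membered carbocycle, identical with C1–C11 of farnesyl diphosphate. The key step exploits this: a sesquiterpene cyclase ionises the acyclic, achiral diphosphate, closes the eleven-membered humulyl cation and then forms the transannular C1′–C9′ bond, so that this ring contracts by two atoms to the nine-membered ring while the cyclobutane, both stereocentres and the exocyclic alkene are set in the same operation.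

Key step: step 2

Remarks and assumptions
- Numbering: hirsutane numbering without primes for the triquinane half (ring A: C1, C2, C9, C10, C11; ring B: C2, C3, C7, C8, C9; ring C: C3 to C7; C15 is the pyran CH2), primed caryophyllane numbering for the other half (cyclobutane C1′, C9′, C10′, C11′; nine-membered ring C1′ to C9′).
- Read from the structure, the ring fusion of the caryophyllane half is (1′S,9′R): it is the (+)-enantiomer of β-caryophyllene, the mirror image of the abundant plant hydrocarbon, so the hydrocarbon has to be made.
- Assumption: a recombinant (+)-β-caryophyllene synthase (EC 4.2.3.89, as found in Streptomyces griseus) is used; because this enzyme can hydrate its product further to caryolan-1-ol, it is run under an organic overlay or as a variant without that second activity.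
- Assumption: the (S,S)-lithium amide of step 7 removes the proton on the carbon that becomes C3; should the sense prove opposite, the (R,R)-amide is used.

Step 1
Reactants: 1 (2E,6E)-farnesol
Product: 2 (2E,6E)-farnesyl diphosphate
Conditions: Cl3CCN, (Et3NH)2HPO4, MeCN, rt; NH4+ ion exchange, cellulose chromatography
Reagents that add atoms: bis(triethylammonium) hydrogen phosphate, CC[NH+](CC)CC.CC[NH+](CC)CC.OP(=O)([O-])[O-]
Why: trichloroacetonitrile-activated phosphorylation of the allylic alcohol should give the diphosphate beside mono- and triphosphate, which are separated, and leaves both double-bond geometries untouched.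

Step 2
Reactants: 2 (2E,6E)-farnesyl diphosphate
Product: 5 (+)-β-caryophyllene, via humulyl cation 3 (not isolated), via caryophyllenyl cation 4 (not isolated)
Conditions: recombinant (+)-β-caryophyllene synthase (terpene cyclase), MgCl2, HEPES buffer pH 7.5, glycerol, pentane overlay, 30 °C
Reagents that add atoms: none
Why: Mg-assisted ionisation of the allylic diphosphate gives the farnesyl cation, whose distal C10=C11 bond (farnesyl numbering) attacks C1 to give the eleven-membered E,E-humulyl cation 3; the C2=C3 bond of 3 then attacks the cationic C10 across the ring, which contracts the eleven-membered ring to the nine-membered one and closes the cyclobutane (cation 4), and loss of a proton from the methyl group on C3 gives the exocyclic alkene of 5. This is the native reaction of β-caryophyllene synthases (enzyme class: diphosphate-ionising sesquiterpene cyclase); the closest small-molecule analogy is a transannular cation–olefin (Prins-type) cyclisation, which no reagent is known to perform selectively on a humulene. The macrocycle closes in the 11-endo mode and the four-membered ring in the 4-exo mode with respect to the attacking double bonds. Both ring-fusion stereocentres (1′S,9′R) and their trans relation are fixed by the chiral fold that the active site imposes on the achiral substrate. The step needs the transannular closure to win over proton loss to α-humulene and needs 5 to escape a second protonation; the active-site contour should secure the first and the pentane overlay, which removes 5 as it forms, the second.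

Step 3
Reactants: 6 methyl cyclopent-3-ene-1-carboxylate
Product: 7 methyl 1-methylcyclopent-3-ene-1-carboxylate
Conditions: LiN(i-Pr)2, THF, −78 °C; MeI
Reagents that add atoms: iodomethane, CI
Why: alkylation of the ester enolate with iodomethane; the product is achiral, so no selectivity is needed.

Step 4
Reactants: 7 methyl 1-methylcyclopent-3-ene-1-carboxylate
Product: 8 dichlorocyclobutanone ester (racemic)
Conditions: Cl3CCOCl, Zn–Cu couple, POCl3, Et2O, rt
Reagents that add atoms: trichloroacetyl chloride, O=C(Cl)C(Cl)(Cl)Cl (reacts as dichloroketene, O=C=C(Cl)Cl)
Why: ketene–olefin [2+2] cycloaddition of dichloroketene, expected on the face anti to the ester (the ester on the envelope flap shields its own face and repels the electrophilic ketene), which sets C11 with the ester cis to the future H2 and H9; a minor syn adduct would be removed here or at 10.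

Step 5
Reactants: 8 dichlorocyclobutanone ester
Product: 9 dichlorocyclopentanone ester (racemic)
Conditions: CH2N2, Et2O, MeOH (cat.), 0 °C
Reagents that add atoms: diazomethane, C=[N+]=[N-]
Why: diazomethane ring expansion of the α,α-dichlorocyclobutanone, in which the ring-fusion carbon without chlorine migrates with retention, so that CH2 enters between the carbonyl group and the CH.

Step 6
Reactants: 9 dichlorocyclopentanone ester
Product: 10 meso keto ester
Conditions: Zn, AcOH, 70 °C
Reagents that add atoms: none
Why: reductive dechlorination of the α,α-dichloro ketone by zinc gives the meso cis-bicyclo[3.3.0]octan-3-one without touching a stereocentre.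

Step 7
Reactants: 10 meso keto ester
Product: 11 silyl enol ether (single enantiomer)
Conditions: (S,S)-[PhCH(Me)]2NH, n-BuLi, Me3SiCl (in situ quench), THF, −100 °C
Reagents that add atoms: chlorotrimethylsilane, C[Si](C)(C)Cl
Why: asymmetric deprotonation of the meso ketone by the C2-symmetric chiral lithium amide with internal silyl quench; the choice between the two enantiotopic α-carbons defines the absolute configuration of C2 and C9 and, through step 4, of C11.

Step 8
Reactants: 11 silyl enol ether
Product: 12 α-methyl keto ester
Conditions: BnMe3NF, MeI, 4 Å sieves, THF, rt
Reagents that add atoms: iodomethane, CI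
Why: fluoride-induced desilylation gives the regiodefined ammonium enolate, which should be C-methylated on the convex face before it equilibrates (this centre is planarised again in step 9), under conditions that spare the hindered ester.

Step 9
Reactants: 12 α-methyl keto ester
Product: 13 tetrasubstituted silyl enol ether
Conditions: Me3SiCl, NaI, Et3N, MeCN, rt
Reagents that add atoms: chlorotrimethylsilane, C[Si](C)(C)Cl
Why: silylation under equilibrating conditions (iodotrimethylsilane formed in the flask, amine base) should favour the more substituted enol ether (thermodynamic silyl enol ether formation), which carries the methyl group on the enol carbon.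

Step 10
Reactants: 13 tetrasubstituted silyl enol ether
Product: 15 1,4-diketone ester, via nitronic acid 14 (not isolated)
Conditions: 2-nitropropene, SnCl4, CH2Cl2, −78 °C; then H2O, reflux
Reagents that add atoms: 2-nitropropene, CC(=C)[N+](=O)[O-]; water, O
Why: Mukaiyama–Michael addition to the nitroalkene followed by Nef hydrolysis (nitroalkene as acetonyl cation equivalent); the electrophile should add on the convex face of the cis-bicyclo[3.3.0]octene, cis to H2, which sets the quaternary C3 with its methyl trans to H2 (the anti relation of rings A and C).

Step 11
Reactants: 15 1,4-diketone ester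
Product: 17 triquinane enone acid, via enone ester 16 (not isolated)
Conditions: KOH, MeOH/H2O, reflux; then aq. HCl
Reagents that add atoms: potassium hydroxide, [K+].[OH-]
Why: intramolecular aldol condensation (the methyl ketone enolate adds to the ring ketone, the only mode that can dehydrate) closes ring C as the cis-anti-cis triquinane enone, and the same base then saponifies the hindered methyl ester.

Step 12
Reactants: 17 triquinane enone acid
Product: 18 epoxy ketone acid
Conditions: H2O2 (30% aq.), NaOH, MeOH, 0 °C; then aq. HCl
Reagents that add atoms: hydrogen peroxide, OO
Why: Weitz–Scheffer nucleophilic epoxidation of the enone, in which hydroperoxide should add to C7 on the face cis to the C3 methyl, the only face that keeps rings B and C cis-fused; both new centres disappear again in step 13.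

Step 13
Reactants: 18 epoxy ketone acid
Product: 19 diosphenol acid
Conditions: H2SO4 (cat.), AcOH, 15 °C
Reagents that add atoms: none
Why: acid-catalysed isomerisation of the α,β-epoxy ketone to the diosphenol by ionisation of the tertiary C7–O bond and loss of H6, as known for 4,5-epoxy-3-keto steroids; the 6-hydroxy enone is in tautomeric equilibrium with the 5,6-dione.

Step 14
Reactants: 19 diosphenol acid; 5 (+)-β-caryophyllene
Product: 21 sterhirsutin D, via methylene dione 20 (not isolated)
Conditions: (CH2O)n, NaOAc, AcOH (cat.), 5 (1.5 equiv), 1,4-dioxane, 80 °C, sealed tube
Reagents that add atoms: paraformaldehyde (formaldehyde), C=O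
Why: domino Knoevenagel/hetero-Diels–Alder reaction, in which condensation with formaldehyde at C4 (the only enolisable carbon that can dehydrate) gives the acyl-activated oxadiene 20, which should add to the strained E-C4′=C5′ bond of 5 with oxygen on the more substituted C4′ and suprafacially on the exposed face of the trans-cycloalkene (the face peracids use), setting C4′ and C5′, while C7 settles as the cis-fused epimer.

Compound list
1 | (2E,6E)-farnesol | CC(C)=CCC/C(C)=C/CC/C(C)=C/CO | starting material
2 | (2E,6E)-farnesyl diphosphate (handled as its ammonium salt) | CC(C)=CCC/C(C)=C/CC/C(C)=C/COP(=O)(O)OP(=O)(O)O | intermediate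
3 | (E,E)-humulyl cation (eleven-membered ring, cationic CH next to the CMe2 carbon, enzyme-bound) | C/C1=C\CC(C)(C)[CH+]CC/C(C)=C/CC1 | intermediate
4 | caryophyllenyl cation (trans-fused bicyclo[7.2.0]undecane, tertiary cation at C8′, enzyme-bound) | C/C1=C\CC[C+](C)[C@@H]2CC([C@H]2CC1)(C)C | intermediate
5 | (+)-β-caryophyllene, (1S,4E,9R)-4,11,11-trimethyl-8-methylidenebicyclo[7.2.0]undec-4-ene | C/C1=C\CCC(=C)[C@@H]2CC([C@H]2CC1)(C)C | intermediate
6 | methyl cyclopent-3-ene-1-carboxylate | COC(=O)C1CC=CC1 | starting material
7 | methyl 1-methylcyclopent-3-ene-1-carboxylate | COC(=O)C1(C)CC=CC1 | intermediate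
8 | dichlorocyclobutanone ester: methyl 7,7-dichloro-3-methyl-6-oxo-cis-bicyclo[3.2.0]heptane-3-carboxylate, racemic, ester cis to the ring-fusion hydrogens | O=C1[C@H]2C[C@](C)(C(=O)OC)C[C@H]2C1(Cl)Cl | intermediate
9 | dichlorocyclopentanone ester: methyl 2,2-dichloro-7-methyl-3-oxo-cis-bicyclo[3.3.0]octane-7-carboxylate, racemic, ester cis to the ring-fusion hydrogens | O=C1C[C@H]2C[C@](C)(C(=O)OC)C[C@H]2C1(Cl)Cl | intermediate
10 | meso keto ester: methyl 3-methyl-7-oxo-cis-bicyclo[3.3.0]octane-3-carboxylate, ester exo (cis to the ring-fusion hydrogens) | O=C1C[C@H]2C[C@](C)(C(=O)OC)C[C@H]2C1 | intermediate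
11 | silyl enol ether: methyl 3-methyl-7-(trimethylsilyloxy)-cis-bicyclo[3.3.0]oct-6-ene-3-carboxylate, enol double bond towards the future C3 | C1=C(O[Si](C)(C)C)C[C@H]2C[C@](C)(C(=O)OC)C[C@H]21 | intermediate
12 | α-methyl keto ester: methyl 3,6-dimethyl-7-oxo-cis-bicyclo[3.3.0]octane-3-carboxylate, 6-methyl exo | O=C1C[C@H]2C[C@](C)(C(=O)OC)C[C@H]2[C@@H]1C | intermediate
13 | tetrasubstituted silyl enol ether: methyl 3,6-dimethyl-7-(trimethylsilyloxy)-cis-bicyclo[3.3.0]oct-6-ene-3-carboxylate | CC1=C(O[Si](C)(C)C)C[C@H]2C[C@](C)(C(=O)OC)C[C@H]21 | intermediate
14 | nitronic acid of the Michael adduct (aci-nitro form of the 6-(2-nitropropyl) ketone) | O=C1C[C@H]2C[C@](C)(C(=O)OC)C[C@H]2[C@]1(C)CC(C)=[N+]([O-])O | intermediate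
15 | 1,4-diketone ester: methyl 3,6-dimethyl-7-oxo-6-(2-oxopropyl)-cis-bicyclo[3.3.0]octane-3-carboxylate, acetonyl group cis to the ring-fusion hydrogens | O=C1C[C@H]2C[C@](C)(C(=O)OC)C[C@H]2[C@]1(C)CC(C)=O | intermediate
16 | enone ester: methyl ester of 17 | C1C(=O)C=C2C[C@H]3C[C@](C)(C(=O)OC)C[C@H]3[C@]12C | intermediate
17 | triquinane enone acid: cis-anti-cis 15-norhirsutane, C5 ketone, C6=C7 double bond, angular C3 methyl, C11 methyl and C11 carboxylic acid (acid cis to H2 and H9) | C1C(=O)C=C2C[C@H]3C[C@](C)(C(=O)O)C[C@H]3[C@]12C | intermediate
18 | epoxy ketone acid: 6,7-epoxide of 17, oxygen cis to the C3 methyl | C1C(=O)[C@H]2O[C@]23C[C@H]4C[C@](C)(C(=O)O)C[C@H]4[C@]13C | intermediate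
19 | diosphenol acid: 6-hydroxy-5-oxo-6-ene tautomer of the 15-norhirsutane-5,6-dione acid | C1C(=O)C(O)=C2C[C@H]3C[C@](C)(C(=O)O)C[C@H]3[C@]12C | intermediate
20 | methylene dione: 4-methylidene-5,6-dioxohirsutane acid, H7 cis to the C3 methyl | C=C1C(=O)C(=O)[C@@H]2C[C@H]3C[C@](C)(C(=O)O)C[C@H]3[C@]12C | intermediate
21 | sterhirsutin D | C=C1CC[C@@H]2CC3=C(O[C@@]2(C)CC[C@H]2[C@H]1CC2(C)C)C(=O)[C@@H]1C[C@H]2C[C@](C)(C(=O)O)C[C@H]2[C@]31C | target

Total step count: 14. Longest linear sequence: 12 steps (6 to 21, steps 3 to 14); the caryophyllene branch (steps 1 and 2) joins in step 14.

Steps most likely to fail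

Step 14. What may go wrong: the free diosphenol may add as a carbon nucleophile to the methylene dione faster than 5 does (methylene-bridged dimer), condensation at the neopentyl C4 may be too slow, and discrimination between the two faces of 5 may be moderate. The fallback sets out from 18 and comes back at 21. 18 is deprotonated at C4, its only enolisable position (LiN(i-Pr)2, 2.2 equiv, THF, −78 °C), and trapped with dimethylmethyleneammonium iodide in a Mannich reaction to give the dimethylaminomethyl epoxy ketone F1. Isomerisation as in step 13 gives the diosphenol Mannich base F2. F2 is then heated with 5 in toluene at 100 °C: thermal loss of dimethylamine, the way ortho-quinone methides are released from phenolic Mannich bases, should give 20 in the absence of formaldehyde and of unsubstituted diosphenol, and 20 is trapped by 5 to give 21.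

Step 2. What may go wrong: the enzyme-bound product may be protonated a second time and captured by water (caryolan-1-ol), proton loss may occur early (α-humulene), and 2 may be lost by solvolysis or the enzyme slowed by diphosphate. The fallback sets out from 1 and comes back at 5. 1 is fed to an Escherichia coli culture that co-expresses a farnesol-accepting alcohol kinase, an isopentenyl phosphate kinase of relaxed chain-length tolerance and the cyclase, under a dodecane layer. 2 is then formed and cyclised inside the cell, diphosphate is removed by the cellular pyrophosphatase, and 5 partitions into the dodecane before it can be protonated again. This fallback makes no new compound (F0).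

Step 7. What may go wrong: poor discrimination of the enantiotopic protons, or erosion by proton exchange before silylation. The fallback sets out from 10 and comes back at 12. 10 is condensed with 1-amino-2-(methoxymethyl)pyrrolidine (SAMP or RAMP, whichever enantiomer furnishes 12) to give the hydrazone F3. Deprotonation with LiN(i-Pr)2 and methylation with MeI give the methylated hydrazone F4; here the auxiliary dictates the face of alkylation and, together with the exo preference of the bicycle, selects one of the two enantiotopic α-carbons. Aqueous oxalic acid releases 12 and the auxiliary.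

Further compounds
F1 | step 14 | dimethylaminomethyl epoxy ketone: 18 carrying CH2NMe2 at C4 (C4 epimers) | CN(C)CC1C(=O)[C@H]2O[C@]23C[C@H]4C[C@](C)(C(=O)O)C[C@H]4[C@]13C
F2 | step 14 | diosphenol Mannich base: 19 carrying CH2NMe2 at C4 (C4 epimers) | CN(C)CC1C(=O)C(O)=C2C[C@H]3C[C@](C)(C(=O)O)C[C@H]3[C@]12C
F0 | step 2 | none | none
F3 | step 7 | SAMP or RAMP hydrazone of 10 (the auxiliary is written without its stereodescriptor here and in F4) | COCC1CCCN1N=C1C[C@H]2C[C@](C)(C(=O)OC)C[C@H]2C1
F4 | step 7 | methylated hydrazone: SAMP or RAMP hydrazone of 12 | COCC1CCCN1N=C1C[C@H]2C[C@](C)(C(=O)OC)C[C@H]2[C@@H]1C
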